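In a one-step world the complex stops at one exchange, the leaving ligand is carried off, and 100 % of the charge stands as complex with one exchanged; the real scheme goes further.

| setting | cedar | larch | elm | flask |
|---|---|---|---|---|
| starting complex | 0.18 M | 0.29 M | 0.13 M | 0.13 M |
| incoming ligand | 0.39 M | 0.39 M | 0.78 M | 0.390 M |
| remark | run made earlier | run made earlier | run made earlier |  |
| time |  |  |  | 15 min |

| run | time / min | complex with one exchanged / % | complex with two exchanged / % |
|---|---|---|---|
| cedar | 1.50 | 50.0 | 1.9 |
| cedar | 5.00 | 41.3 | 1.7 |
| cedar | 8.00 | 38.5 | 2.5 |
| cedar | 12.0 | 33.7 | 1.3 |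
| cedar | 20.0 | 28.7 | 4.5 |
| larch | 1.33 | 43.1 | 1.5 |
| larch | 2.50 | 42.7 | 0.4 |
| larch | 5.00 | 40.2 | 0.8 |
| larch | 10.0 | 39.3 | 1.2 |
| larch | 20.0 | 34.4 | 3.6 |
| elm | 4.00 | 27.0 | 0.7 |
| elm | 8.00 | 11.1 | 3.0 |
| elm | 10.0 | 8.0 | 1.4 |
| elm | 15.0 | 2.0 | 1.4 |
| elm | 20.0 | 0.2 | 0 |

(standard deviation of a reading: 1 percentage point)

- the earlier runs were read with a standard deviation of 1 percentage point
- reactions considered so far: starting complex + incoming ligand <-> leaving ligand + complex with one exchanged; complex with one exchanged + incoming ligand <-> leaving ligand + complex with two exchanged; complex with two exchanged + incoming ligand <-> leaving ligand + complex with three exchanged; complex with two exchanged <-> isomer of the product; leaving ligand -> by-product carried off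

* equivalents of incoming ligand to starting complex, everything else as given, that leave most complex with one exchanged at 15 min
* the amount of complex with one exchanged then, in percent of the starting complex charged
* the amount of complex with one exchanged with the amounts as given

I follow one molecule. The cedar run reads 50.0 % of complex with one exchanged by 1.50 min, so the first fork comes early. The later loss I read from the tail of the elm run, 8.0 % at 10.0 min and 2.0 % at 15.0 min. Taking the ligand there as its charge less 3 per complex, 0.390 M, gives a second-order constant κ for that loss of about 0.711 M⁻¹ min⁻¹, a reading with the scatter of those points.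

The opposite extreme is pseudo-first-order: ligand held at its charge less one exchange per complex leaves 6.25 % in the flask. I expect the flask above that figure: complex with two exchanged stays low in the readings, so I let each drained molecule take two more ligands, and the ligand falls during the run.

At 3.00 equivalents, the ligand then shrinks in step with the pool p of complex with one exchange or none. The pool, as a fraction of the charge, therefore falls as θ/(θ+t) at time t, where θ is the drain time, in which it falls to half: 5.41 min. I reckon a pool of 26.5 % in the flask at 15 min, and put the optimum near one equivalent, where the ligand pays for the first exchange.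

The forecast says 30 %, and 41 % at 1.8 equiv, holding that “Lowering the ligand trades plateau height against decay”. Its optimum lies above mine.

The flask gives 25.1 %, and the best is 52.7 % at 0.993 equiv.

    starting complex + incoming ligand ⇌ leaving ligand + complex with one exchanged (K = 0.360, k = 0.170 M⁻¹ s⁻¹)
    complex with one exchanged + incoming ligand ⇌ leaving ligand + complex with two exchanged (K = 0.200, k = 0.0110 M⁻¹ s⁻¹)
    complex with two exchanged + incoming ligand ⇌ leaving ligand + complex with three exchanged (K = 3.00, k = 0.900 M⁻¹ s⁻¹)
    complex with two exchanged ⇌ isomer of the product (K = 4.60, k = 0.130 s⁻¹)
    leaving ligand → by-product carried off (k = 0.0130 s⁻¹)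

At 1.50 min the flask holds 31.6 % starting complex and 53.7 % complex with one exchanged. The second exchange runs on while ligand remains, 25.8 % of its charge at 15.0 min, when complex with three exchanged stands at 59.0 % and the pool at 30.8 % against my 26.5 %. A neighbouring flask with the same charges, read at 1.0 h, has a pool of 8.36 %, and θ/(θ+t) gives 8.27 %.

The earlier runs and the new flask are calculated for an exercise.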